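## Retrosynthetic overview

1. Target ⇒ double Wittig at C11=C12 and C11'=C12': C10 trienedial 13 plus two (S)-C15 dienylphosphonium salts 12.
2. 12 ⇒ acetate 11 ⇒ Julia–Kocienski olefination at C7=C8 of (S)-α-cyclogeranyl heteroaryl sulfones with the C5 acetoxy-enal 9.
3. Two such sulfone arms (one on benzothiazole C2, one on tetrazole C5) sit on one 6-(tetrazol-1-yl)benzothiazole core (8), so both ε-rings and both C6 stereocentres come from one enantioselective proton-initiated double cyclization of the bis(geranyl sulfone) 7.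
4. 7 ⇒ 6-amino-1,3-benzothiazole-2-thiol: S-geranylation, then amine → isothiocyanate → tetrazolethiolate → second S-geranylation, then S-oxidation; each arm takes one equivalent of geranyl bromide in its own step.
5. Ring order: the tetrazole of the linker (step 2), then both cyclohexene rings at the same time (step 4); no ring is formed afterwards.

Assumption: 1, geranyl bromide (≥97% E), 9 and 13 are bought (9 and 13 as industrial terpenoid building blocks); the binaphthol monoether ligand of step 4 is a known compound (one O-benzylation of (R)-BINOL), is recovered, and its preparation is not counted.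

Abbreviation used in names: geranyl = (2E)-3,7-dimethylocta-2,6-dien-1-yl.

## Route

Step 1
Reactants: 1 6-amino-1,3-benzothiazole-2-thiol; 2 geranyl bromide
Product: 3 2-(geranylsulfanyl)-1,3-benzothiazol-6-amine
Conditions: K2CO3 (1.1 equiv), DMF, 0 °C → rt, 2 h
Reagents that add atoms: none
Why: Only the acidic heteroaryl thiol is deprotonated by K2CO3, and its soft thiolate sulfur displaces the primary allylic bromide by SN2 S-alkylation far faster than the aniline nitrogen reacts, leaving the E-alkene untouched.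

Step 2
Reactants: 3 2-(geranylsulfanyl)-1,3-benzothiazol-6-amine; 2 geranyl bromide
Product: 6 2-(geranylsulfanyl)-6-[5-(geranylsulfanyl)-1H-tetrazol-1-yl]-1,3-benzothiazole, via aryl isothiocyanate 4 (not isolated), via sodium tetrazolethiolate 5 (not isolated)
Conditions: CSCl2 (1.1 equiv), CH2Cl2/sat. aq. NaHCO3, 0 °C → rt; then NaN3 (1.1 equiv), i-PrOH/H2O, 75 °C; then 2 (1.1 equiv), THF, rt
Reagents that add atoms: thiophosgene, S=C(Cl)Cl; sodium azide, [Na+].[N-]=[N+]=[N-]
Why: The aniline is thiocarbonylated to the aryl isothiocyanate, azide adds to its carbon and the thiocarbamoyl azide closes to the 1-aryl-tetrazole-5-thiolate (azide–isothiocyanate cyclization), and this second thiolate is S-alkylated by the allylic bromide (SN2).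

Step 3
Reactants: 6 2-(geranylsulfanyl)-6-[5-(geranylsulfanyl)-1H-tetrazol-1-yl]-1,3-benzothiazole
Product: 7 2-(geranylsulfonyl)-6-[5-(geranylsulfonyl)-1H-tetrazol-1-yl]-1,3-benzothiazole
Conditions: (NH4)6Mo7O24·4H2O (20 mol%), 30% H2O2 (10 equiv), EtOH/THF, 0 °C → rt
Reagents that add atoms: hydrogen peroxide, OO
Why: Molybdate-catalysed sulfide-to-sulfone oxidation with H2O2 is selective for sulfur over trisubstituted alkenes and is the standard preparation of benzothiazolyl and tetrazolyl sulfones for Julia–Kocienski chemistry.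

Step 4
Reactants: 7 2-(geranylsulfonyl)-6-[5-(geranylsulfonyl)-1H-tetrazol-1-yl]-1,3-benzothiazole
Product: 8 2-({[(1S)-2,6,6-trimethylcyclohex-2-en-1-yl]methyl}sulfonyl)-6-[5-({[(1S)-2,6,6-trimethylcyclohex-2-en-1-yl]methyl}sulfonyl)-1H-tetrazol-1-yl]-1,3-benzothiazole
Conditions: SnCl4 (3.0 equiv) + (R)-2'-(2-fluorobenzyloxy)-1,1'-binaphthalen-2-ol (3.3 equiv), CH2Cl2/toluene, −78 °C, 48 h; aq. NaHCO3; chromatography, recrystallization (EtOAc/heptane)
Reagents that add atoms: none
Why: Proposed new method: the chiral Brønsted acid formed from SnCl4 and the (R)-binaphthol monoether protonates each terminal isopropylidene group on one enantiotopic face while the 2,3-alkene of that geranyl unit closes the six-membered ring through a chair-like transition state, and the tertiary C5 cation then loses the ring C4 proton to give the endocyclic olefin, so both rings and both C6 centres are set as S in one operation (the chair fold that this (R)-acid imposes when homofarnesol derivatives are cyclized to (−)-ambrox, whose C5 maps onto C6 here); the closest known reaction types are the enantioselective proton-initiated polyene cyclization with SnCl4–binaphthol acids and the protic-acid cyclization of geranyl aryl sulfones to α-cyclogeranyl sulfones.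

Step 5
Reactants: 8 2-({[(1S)-2,6,6-trimethylcyclohex-2-en-1-yl]methyl}sulfonyl)-6-[5-({[(1S)-2,6,6-trimethylcyclohex-2-en-1-yl]methyl}sulfonyl)-1H-tetrazol-1-yl]-1,3-benzothiazole; 9 (2E)-4-acetoxy-2-methylbut-2-enal
Product: 11 (2E,4E)-3-methyl-5-[(1S)-2,6,6-trimethylcyclohex-2-en-1-yl]penta-2,4-dien-1-yl acetate, via dipotassium bis(sulfonyl carbanion) 10 (not isolated)
Conditions: KN(SiMe3)2 (2.2 equiv), DME, −78 °C, 15 min; then 9 (2.4 equiv), −78 °C → rt; AcOH quench
Reagents that add atoms: none
Why: Julia–Kocienski olefination: each α-sulfonyl carbanion adds to the enal, the alkoxide transfers the benzothiazole or tetrazole ring by Smiles rearrangement and SO2 plus the heteroaryl oxide are expelled to give mainly the E alkene at C7=C8, and C6 (β to the carbanion, not acidic) is untouched, so one molecule of 8 delivers two molecules of 11.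

Step 6
Reactants: 11 (2E,4E)-3-methyl-5-[(1S)-2,6,6-trimethylcyclohex-2-en-1-yl]penta-2,4-dien-1-yl acetate
Product: 12 [(2E,4E)-3-methyl-5-[(1S)-2,6,6-trimethylcyclohex-2-en-1-yl]penta-2,4-dien-1-yl]triphenylphosphonium bromide
Conditions: PPh3·HBr (1.05 equiv), MeOH, rt, 16 h
Reagents that add atoms: triphenylphosphine hydrobromide, Br.c1ccc(cc1)P(c1ccccc1)c1ccccc1
Why: Acid-mediated allylic substitution through the dienyl cation (the way retinyl acetate and vinyl-ionols are turned into Wittig salts) places PPh3 on the terminal carbon and lets C7=C8 and C9=C10 relax to E,E, with C6 not involved.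

Step 7
Reactants: 12 [(2E,4E)-3-methyl-5-[(1S)-2,6,6-trimethylcyclohex-2-en-1-yl]penta-2,4-dien-1-yl]triphenylphosphonium bromide; 13 (2E,4E,6E)-2,7-dimethylocta-2,4,6-trienedial
Product: 16 (6S,6'S)-ε,ε-carotene (all-E), via dienyl phosphorane 14 (not isolated), via 11Z-rich crude carotene 15 (not isolated)
Conditions: 12 (2.1 equiv), NaOMe (2.2 equiv), CH2Cl2/MeOH, 0 °C → rt; then heptane, reflux, N2, dark; crystallization
Reagents that add atoms: none
Why: Double Wittig olefination of the dialdehyde by the dienyl ylide builds C11=C12 and C11'=C12' (the classical C15 + C10 + C15 carotenoid assembly, which preserves C6 in ε end groups), and thermal Z/E isomerization with crystallization funnels the 11Z isomers to the all-E compound.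

## Compound list

1 | 6-amino-1,3-benzothiazole-2-thiol (6-amino-2-mercaptobenzothiazole) | Nc1ccc2nc(S)sc2c1 | starting material
2 | geranyl bromide, (2E)-1-bromo-3,7-dimethylocta-2,6-diene | CC(C)=CCC/C(C)=C/CBr | starting material
3 | 2-(geranylsulfanyl)-1,3-benzothiazol-6-amine, i.e. 2-{[(2E)-3,7-dimethylocta-2,6-dien-1-yl]sulfanyl}-1,3-benzothiazol-6-amine | CC(C)=CCC/C(C)=C/CSc1nc2ccc(N)cc2s1 | intermediate
4 | 2-(geranylsulfanyl)-6-isothiocyanato-1,3-benzothiazole | CC(C)=CCC/C(C)=C/CSc1nc2ccc(N=C=S)cc2s1 | intermediate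
5 | sodium 1-[2-(geranylsulfanyl)-1,3-benzothiazol-6-yl]-1H-tetrazole-5-thiolate | [Na+].CC(C)=CCC/C(C)=C/CSc1nc2ccc(cc2s1)-n1nnnc1[S-] | intermediate
6 | 2-(geranylsulfanyl)-6-[5-(geranylsulfanyl)-1H-tetrazol-1-yl]-1,3-benzothiazole | CC(C)=CCC/C(C)=C/CSc1nc2ccc(cc2s1)-n1nnnc1SC/C=C(\C)CCC=C(C)C | intermediate
7 | 2-(geranylsulfonyl)-6-[5-(geranylsulfonyl)-1H-tetrazol-1-yl]-1,3-benzothiazole | CC(C)=CCC/C(C)=C/CS(=O)(=O)c1nc2ccc(cc2s1)-n1nnnc1S(=O)(=O)C/C=C(\C)CCC=C(C)C | intermediate
8 | 2-({[(1S)-2,6,6-trimethylcyclohex-2-en-1-yl]methyl}sulfonyl)-6-[5-({[(1S)-2,6,6-trimethylcyclohex-2-en-1-yl]methyl}sulfonyl)-1H-tetrazol-1-yl]-1,3-benzothiazole | CC1=CCCC(C)(C)[C@@H]1CS(=O)(=O)c1nc2ccc(cc2s1)-n1nnnc1S(=O)(=O)C[C@@H]1C(C)=CCCC1(C)C | intermediate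
9 | (2E)-4-acetoxy-2-methylbut-2-enal | CC(=O)OC/C=C(\C)C=O | starting material
10 | dipotassium α,α'-dicarbanion of 8 | [K+].[K+].CC1=CCCC(C)(C)[C@@H]1[CH-]S(=O)(=O)c1nc2ccc(cc2s1)-n1nnnc1S(=O)(=O)[CH-][C@@H]1C(C)=CCCC1(C)C | intermediate
11 | (2E,4E)-3-methyl-5-[(1S)-2,6,6-trimethylcyclohex-2-en-1-yl]penta-2,4-dien-1-yl acetate | CC1=CCCC(C)(C)[C@@H]1/C=C/C(C)=C/COC(C)=O | intermediate
12 | [(2E,4E)-3-methyl-5-[(1S)-2,6,6-trimethylcyclohex-2-en-1-yl]penta-2,4-dien-1-yl]triphenylphosphonium bromide | CC1=CCCC(C)(C)[C@@H]1/C=C/C(C)=C/C[P+](c1ccccc1)(c1ccccc1)c1ccccc1.[Br-] | intermediate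
13 | (2E,4E,6E)-2,7-dimethylocta-2,4,6-trienedial | O=C/C(C)=C/C=C/C=C(\C)C=O | starting material
14 | (2E,4E)-3-methyl-5-[(1S)-2,6,6-trimethylcyclohex-2-en-1-yl]penta-2,4-dienylidene(triphenyl)phosphorane | CC1=CCCC(C)(C)[C@@H]1/C=C/C(C)=C/C=P(c1ccccc1)(c1ccccc1)c1ccccc1 | intermediate
15 | crude (6S,6'S)-ε,ε-carotene rich in 11Z and 11'Z isomers (drawn as 11Z,11'Z) | CC1=CCCC(C)(C)[C@@H]1/C=C/C(C)=C/C=C\C(C)=C\C=C\C=C(C)\C=C/C=C(C)/C=C/[C@@H]1C(C)=CCCC1(C)C | intermediate
16 | (6S,6'S)-ε,ε-carotene (all-E) | CC1=CCCC(C)(C)[C@@H]1/C=C/C(C)=C/C=C/C(C)=C/C=C/C=C(C)/C=C/C=C(C)/C=C/[C@@H]1C(C)=CCCC1(C)C | target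

## Step count and risks

Total step count: 7. Longest linear sequence: 7 (1 → 3 → 6 → 7 → 8 → 11 → 12 → 16); 2, 9 and 13 are bought.

**Step 4 (most likely to fail).** This step is untested on such a substrate. The allylic sulfonyl group lowers the nucleophilicity of the ring-closing alkene, so closure at −78 °C may be slow. Exocyclic-olefin isomers may form alongside the wanted endocyclic one. SnCl4 may ionize the allylic C–S bond, and the benzothiazole nitrogen binds part of it, which is why three equivalents are used. The sense of induction is inferred by analogy; if it proves opposite on this substrate, the (S)-ligand is used instead. Per-site selectivity may be only about 9:1, which would give roughly 81% (S,S), 9% each of (S,R) and (R,S), and 1% (R,R). Because both arms are on one core, removing the two unlike diastereomers would leave (S,S) material of about 97% ee. Whether crystallization or chromatography separates them is unproven; if not, the same chiral SFC as below is used.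

Fallback, setting out from 7 and coming back at 8: treat 7 with concentrated H2SO4 in AcOH at 10–20 °C, the classical protic cyclization of geranyl aryl sulfones. Both rings still close in one operation but without absolute control, which gives 2-({[2,6,6-trimethylcyclohex-2-en-1-yl]methyl}sulfonyl)-6-[5-({[2,6,6-trimethylcyclohex-2-en-1-yl]methyl}sulfonyl)-1H-tetrazol-1-yl]-1,3-benzothiazole F1 as the equimolar mixture of its four stereoisomers. Preparative chiral SFC on an amylose carbamate phase then isolates the (S,S) isomer, which is 8. Asymmetric catalysis is replaced by resolution, at the cost of at most 25% recovery.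

**Step 5.** The carbanions are neopentyl-like and hindered, and the benzothiazolyl sulfone arm can self-condense if the carbanion is held too long or too warm. The enal carries acidic γ-protons and an acetate, and E/Z control with an enal partner is moderate.

Fallback, setting out from 8 and coming back at 11, a classical Julia alkylation–elimination in place of the carbonyl olefination: deprotonate 8 twice with LiN(SiMe3)2 (THF, −78 °C) and alkylate with (2E)-4-bromo-3-methylbut-2-en-1-yl acetate. This gives 2-({(3E)-5-acetoxy-3-methyl-1-[(1S)-2,6,6-trimethylcyclohex-2-en-1-yl]pent-3-en-1-yl}sulfonyl)-6-[5-({(3E)-5-acetoxy-3-methyl-1-[(1S)-2,6,6-trimethylcyclohex-2-en-1-yl]pent-3-en-1-yl}sulfonyl)-1H-tetrazol-1-yl]-1,3-benzothiazole F2, as epimers at the sulfonyl-bearing carbons, which does not matter. KOt-Bu in THF at −20 °C then removes an allylic C8 proton on each arm and expels the heteroaryl sulfinate in a 1,2-elimination (AcOH quench), giving 11. The weak point is competing removal of the C6 proton.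

**Step 6.** The acid and the dienyl cation could cause proton loss from C6 (a retro-type triene, losing the stereocentre) or leave 9Z material.

Fallback, setting out from 11 and coming back at 16, a neutral phosphonate route in place of the Wittig salt: methanolysis (K2CO3 cat., MeOH) gives (2E,4E)-3-methyl-5-[(1S)-2,6,6-trimethylcyclohex-2-en-1-yl]penta-2,4-dien-1-ol F3. PBr3 with pyridine in Et2O at −20 °C then gives (1S)-1-[(1E,3E)-5-bromo-3-methylpenta-1,3-dien-1-yl]-2,6,6-trimethylcyclohex-2-ene F4. A Michaelis–Arbuzov reaction with P(OEt)3 at 90 °C gives diethyl [(2E,4E)-3-methyl-5-[(1S)-2,6,6-trimethylcyclohex-2-en-1-yl]penta-2,4-dien-1-yl]phosphonate F5. Finally F5 (2.1 equiv) and 13 with NaOMe in THF/MeOH (0 °C → rt, AcOH quench) undergo a double Horner–Wadsworth–Emmons olefination, E-selective at C11=C12, to give 16 directly.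

Further compounds
F1 | step 4 | 2-({[2,6,6-trimethylcyclohex-2-en-1-yl]methyl}sulfonyl)-6-[5-({[2,6,6-trimethylcyclohex-2-en-1-yl]methyl}sulfonyl)-1H-tetrazol-1-yl]-1,3-benzothiazole, equimolar mixture of the four stereoisomers (ring stereocentres undefined) | CC1=CCCC(C)(C)C1CS(=O)(=O)c1nc2ccc(cc2s1)-n1nnnc1S(=O)(=O)CC1C(C)=CCCC1(C)C
F2 | step 5 | 2-({(3E)-5-acetoxy-3-methyl-1-[(1S)-2,6,6-trimethylcyclohex-2-en-1-yl]pent-3-en-1-yl}sulfonyl)-6-[5-({(3E)-5-acetoxy-3-methyl-1-[(1S)-2,6,6-trimethylcyclohex-2-en-1-yl]pent-3-en-1-yl}sulfonyl)-1H-tetrazol-1-yl]-1,3-benzothiazole (epimers at the sulfonyl-bearing carbons) | CC1=CCCC(C)(C)[C@@H]1C(C/C(C)=C/COC(C)=O)S(=O)(=O)c1nc2ccc(cc2s1)-n1nnnc1S(=O)(=O)C(C/C(C)=C/COC(C)=O)[C@@H]1C(C)=CCCC1(C)C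
F3 | step 6 | (2E,4E)-3-methyl-5-[(1S)-2,6,6-trimethylcyclohex-2-en-1-yl]penta-2,4-dien-1-ol | CC1=CCCC(C)(C)[C@@H]1/C=C/C(C)=C/CO
F4 | step 6 | (1S)-1-[(1E,3E)-5-bromo-3-methylpenta-1,3-dien-1-yl]-2,6,6-trimethylcyclohex-2-ene | CC1=CCCC(C)(C)[C@@H]1/C=C/C(C)=C/CBr
F5 | step 6 | diethyl [(2E,4E)-3-methyl-5-[(1S)-2,6,6-trimethylcyclohex-2-en-1-yl]penta-2,4-dien-1-yl]phosphonate | CC1=CCCC(C)(C)[C@@H]1/C=C/C(C)=C/CP(=O)(OCC)OCC
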